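## Retrosynthetic overview

1. I avoid the obvious cut, which couples two finished bicycles across the C12–C13 bridge or at the enone β-carbon. Only ring D (the gem-dimethylcyclohexane) exists when the C30 skeleton is assembled.
2. Last step: a retro-oxa-Michael opens a temporary C10–O–C14 tetrahydropyran. This releases the enone and the C10 tertiary alcohol together.
3. Key step: one Lewis-acid cascade on a diepoxy-alkene, terminated by the C14 tertiary OH. It builds oxepane A, cyclohexane B and the temporary THP. It sets C6, C10 and C11, while C3 and C7 come from the Shi epoxides.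
4. Ring C closes by a 6-exo enolate-to-epoxide attack (C17–C18), giving the cis C18/C22 fusion and the C19 carbinol. C14–C17 come from crotylation and Wacker oxidation of a "linchpin" methyl ketone, whose CH3 is first alkylated with diepoxyfarnesyl bromide.
5. Ring order: D (purchased, C22 set by asymmetric conjugate addition), then C, then A + B (+ THP) in one step, then the THP is opened.

Assumption (numbering): I use squalene-type numbering. C2–C11 is the benzoxepane (C2 = OCMe2, C3 = CHOH, C6 = angular C–Me, C7 = OCH, C10 = C(Me)OH, C11 = CH). C12/C13 is the bridge, C14=C15(Me) the enone alkene, C16 the C=O, C17 the CH2, C18/C22 the ring-fusion CH, C19 the C(Me)OH and C23 the CMe2. The target is 3S,6S,7S,10S,11S,18S,19S,22R with a cis C18/C22 fusion.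

## Route

**Step 1**
Reactants: 1, 4,4-dimethylcyclohex-2-en-1-one; 2, isopropenylmagnesium bromide
Product: 3, (3S)-4,4-dimethyl-3-(prop-1-en-2-yl)cyclohex-1-en-1-yl triflate
Conditions: CuBr·SMe2 (5 mol %), Taniaphos-type ferrocenyl diphosphine (6 mol %, antipode giving 3S), t-BuOMe, −75 °C; then Comins' reagent, THF, −78→0 °C
Reagents that add atoms: Comins' reagent, Clc1ccc(nc1)N(S(=O)(=O)C(F)(F)F)S(=O)(=O)C(F)(F)F
Why: In this Cu-catalysed asymmetric conjugate addition of a Grignard reagent, the chiral Cu–diphosphine selects one enone face and sets C22, and the regiodefined Mg enolate is O-triflated in situ, which fixes where the C18=C19 alkene will sit.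

**Step 2**
Reactants: 3
Product: 4, (3S)-1,4,4-trimethyl-3-(prop-1-en-2-yl)cyclohex-1-ene
Conditions: MeMgBr, Fe(acac)3 (5 mol %), THF/NMP, −30→0 °C
Reagents that add atoms: methylmagnesium bromide, C[Mg]Br
Why: Iron-catalysed (Kochi–Fürstner) cross-coupling replaces OTf by CH3 without moving the alkene, and it leaves the allylic C22 centre and the isopropenyl group untouched.

**Step 3**
Reactants: 4
Product: 5, (1S,5S,6R)-1,4,4-trimethyl-5-(prop-1-en-2-yl)-7-oxabicyclo[4.1.0]heptane (epoxide O trans to isopropenyl)
Conditions: mCPBA (1.0 equiv), NaHCO3, CH2Cl2, −20 °C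
Reagents that add atoms: mCPBA, OOC(=O)c1cccc(Cl)c1
Why: In this Prilezhaev epoxidation the trisubstituted ring alkene outcompetes the 1,1-disubstituted one (limonene-type selectivity) and is attacked anti to the pseudo-equatorial isopropenyl and the axial C23 methyl, which sets C19 in its final configuration and C18 in the configuration that step 11 will invert.

**Step 4**
Reactants: 5
Product: 6, 1-[(1R,2S,6S)-3,3,6-trimethyl-7-oxabicyclo[4.1.0]heptan-2-yl]ethan-1-one (linchpin ketone, acetyl trans to epoxide O)
Conditions: O3, CH2Cl2, −78 °C; PPh3
Reagents that add atoms: ozone, [O-][O+]=O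
Why: Ozonolysis cleaves the only remaining alkene to the methyl ketone, and the neutral reductive work-up avoids enolisation toward C22 and so avoids β,γ-epoxy-ketone elimination.

**Step 5**
Reactants: 7, (2E,6E)-farnesyl acetate
Product: 8, (2E,6S,7S,10S)-6,7:10,11-diepoxyfarnesyl acetate
Conditions: L-fructose-derived (ent-)Shi ketone, Oxone, K2CO3, n-Bu4NHSO4, MeCN/DMM–aq. Na2B4O7/EDTA (pH ≈10.5), 0 °C
Reagents that add atoms: Oxone (KHSO5), [K+].OOS(=O)(=O)[O-]
Why: In this Shi asymmetric epoxidation the chiral dioxirane gives the (S)-configured epoxides at both remote trisubstituted alkenes, setting C3, C7 and the pre-inversion C6, while the Δ2 alkene is switched off by the allylic acetate.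

**Step 6**
Reactants: 8
Product: 9, (2E,6S,7S,10S)-6,7:10,11-diepoxyfarnesol
Conditions: K2CO3, MeOH, 0 °C
Reagents that add atoms: none
Why: Base-catalysed transesterification removes the acetate, and the trisubstituted epoxides are inert to methoxide at 0 °C.

**Step 7**
Reactants: 9
Product: 10, (2E,6S,7S,10S)-6,7:10,11-diepoxyfarnesyl bromide
Conditions: MsCl, Et3N, THF, −40 °C; then LiBr, THF, 0 °C
Reagents that add atoms: lithium bromide, [Li+].[Br-]
Why: Mesylation followed by SN2 (Finkelstein-type) displacement under non-acidic conditions keeps the E-alkene geometry and both epoxides intact.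

**Step 8**
Reactants: 6; 10
Product: 11, C13-alkylated triepoxy ketone (the acetyl CH3 of 6 now carries the diepoxyfarnesyl chain)
Conditions: 6, LDA, THF, −78 °C; then 10, DMPU, −78→−30 °C
Reagents that add atoms: none
Why: In this kinetic enolate alkylation LDA takes a CH3 proton rather than the hindered tertiary C22–H, and the primary allylic bromide reacts by SN2 to form C12–C13 with no new stereocentre and no epimerisation at C22.

**Step 9**
Reactants: 11; 12, but-2-enyl (crotyl) magnesium chloride
Product: 13, tertiary homoallylic alcohol, C14(OH) bearing CH(CH3)CH=CH2 (C15–C17)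
Conditions: THF, −78 °C
Reagents that add atoms: none (all new atoms come from 12)
Why: The γ-selective (SE2′, cyclic transition state) allyl-Grignard 1,2-addition is faster than enolisation even for hindered ketones, and the C14/C15 epimer mixture it gives does not matter because both centres become sp2 in step 13.

**Step 10**
Reactants: 13
Product: 14, β-hydroxy methyl ketone, C14(OH)–C15H(CH3)–C16(=O)–C17H3
Conditions: PdCl2 (10 mol %), Cu(OAc)2·H2O, O2 (1 atm), DMA/H2O 7:1, 23 °C
Reagents that add atoms: water, O
Why: Acetate-buffered Tsuji–Wacker oxidation touches only the single monosubstituted alkene and gives the Markovnikov ketone, so crotylation plus Wacker delivers a ketone–ketone "aldol" that could not be made directly, while the trisubstituted alkene and the epoxides survive the near-neutral medium.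

**Step 11**
Reactants: 14
Product: 15, cis-fused bicyclic keto-diol (ring C closed; C19–OH and C14–OH free; diepoxy chain intact)
Conditions: LDA (2.3 equiv), THF, −78 °C; DMPU, −78→23 °C; AcOH quench at −20 °C
Reagents that add atoms: none
Why: In this intramolecular enolate–epoxide alkylation (6-enolexo-exo-tet, Fürst–Plattner diaxial opening) the alkoxide/kinetic-enolate dianion resists retro-aldol, and C17 attacks C18 from the face carrying the C14 arm, anti to the epoxide oxygen, which inverts C18, enforces the cis C18/C22 fusion and leaves C19–OH trans to C17.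

**Step 12**
Reactants: 15
Product: 16, pentacyclic 10,14-epoxy (spiro-tetrahydropyran) keto-diol, with rings A and B in place
Conditions: TMSOTf (3 equiv), 2,6-di-tert-butyl-4-methylpyridine (4 equiv), CH2Cl2 (2 mM), −78 °C; Et3N quench; then TBAF/AcOH, THF, 0 °C
Reagents that add atoms: none (TMS groups are removed in the work-up)
Why: Proposed new method: silylation of the terminal epoxide triggers endo attack by the C6–C7 epoxide oxygen at C2 to give a bicyclic epoxonium, which the E C10=C11 alkene opens at C6 with inversion through a chair transition state, and the C10 cation is captured anti and equatorially by the C14–O(H/TMS) six atoms away, so C3 and C7 are retained while C6, C11 and C10 are set in one event; the closest known reactions are TMSOTf-promoted tandem oxa/carbacyclisations of 1,5-diepoxy-alkenes and tertiary-alcohol-terminated polyene cyclisations to 8,13-epoxylabdanes (manoyl oxide type).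

**Step 13**
Reactants: 16
Product: 17, target
Conditions: DBU (2 equiv), PhMe, 23→50 °C
Reagents that add atoms: none
Why: In this E1cB retro-oxa-Michael, deprotonation at C15 (α to C16=O) expels the strained di-tertiary ether oxygen, forming the conjugated tetrasubstituted enone and freeing C10–OH with its C–O bond and configuration intact, and DBU does not remove the γ C22–H so the cis fusion is kept.

## Compound list

| No. | Name | SMILES | Role |
|---|---|---|---|
| 1 | 4,4-dimethylcyclohex-2-en-1-one | O=C1C=CC(C)(C)CC1 | starting material |
| 2 | isopropenylmagnesium bromide | CC(=C)[Mg]Br | starting material |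
| 3 | (3S)-enol triflate | CC(=C)[C@@H]1C=C(OS(=O)(=O)C(F)(F)F)CCC1(C)C | intermediate |
| 4 | (3S)-1,4,4-trimethyl-3-isopropenylcyclohexene | CC(=C)[C@@H]1C=C(C)CCC1(C)C | intermediate |
| 5 | trans-epoxide | CC(=C)[C@@H]1[C@H]2O[C@@]2(C)CCC1(C)C | intermediate |
| 6 | linchpin epoxy methyl ketone | CC(=O)[C@@H]1[C@H]2O[C@@]2(C)CCC1(C)C | intermediate |
| 7 | (2E,6E)-farnesyl acetate | CC(C)=CCC/C(C)=C/CC/C(C)=C/COC(C)=O | starting material |
| 8 | (6S,7S,10S)-diepoxyfarnesyl acetate | CC1(C)O[C@H]1CC[C@]2(C)O[C@H]2CC/C(C)=C/COC(C)=O | intermediate |
| 9 | diepoxyfarnesol | CC1(C)O[C@H]1CC[C@]2(C)O[C@H]2CC/C(C)=C/CO | intermediate |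
| 10 | diepoxyfarnesyl bromide | CC1(C)O[C@H]1CC[C@]2(C)O[C@H]2CC/C(C)=C/CBr | intermediate |
| 11 | triepoxy ketone | CC1(C)O[C@H]1CC[C@]2(C)O[C@H]2CC/C(C)=C/CCC(=O)[C@@H]3[C@H]4O[C@@]4(C)CCC3(C)C | intermediate |
| 12 | crotylmagnesium chloride | CC=CC[Mg]Cl | starting material |
| 13 | tertiary homoallylic alcohol (C14/C15 epimers) | CC1(C)O[C@H]1CC[C@]2(C)O[C@H]2CC/C(C)=C/CCC(O)(C(C)C=C)[C@@H]3[C@H]4O[C@@]4(C)CCC3(C)C | intermediate |
| 14 | β-hydroxy methyl ketone (C14/C15 epimers) | CC1(C)O[C@H]1CC[C@]2(C)O[C@H]2CC/C(C)=C/CCC(O)(C(C)C(C)=O)[C@@H]3[C@H]4O[C@@]4(C)CCC3(C)C | intermediate |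
| 15 | cis-bicyclic keto-diol with diepoxy chain | CC1(C)O[C@H]1CC[C@]2(C)O[C@H]2CC/C(C)=C/CCC3(O)C(C)C(=O)C[C@H]4[C@@H]3C(C)(C)CC[C@]4(C)O | intermediate |
| 16 | pentacyclic 10,14-epoxy spiro-ether | O=C1C[C@H]2[C@H](C(C)(C)CC[C@]2(C)O)C3(CC[C@H]4[C@]5(C)CC[C@H](O)C(C)(C)O[C@H]5CC[C@]4(C)O3)C1C | intermediate |
| 17 | target | CC1=C(CC[C@H]2[C@]3(C)CC[C@H](O)C(C)(C)O[C@H]3CC[C@]2(C)O)[C@@H]2[C@H](CC1=O)[C@@](C)(O)CCC2(C)C | target |

**Stereocentre ledger**
- C22 is set in step 1.
- C19 is set in step 3.
- C18 is set in step 3 and inverted in step 11.
- C3 and C7 are set in step 5.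
- C6 is set in step 5 and inverted in step 12.
- C10 and C11 are set in step 12.
- Compounds 14, 15, 16 and 17 are all isomers of C30H50O5, so the last three steps are pure isomerisations and no protecting groups are used.

## Step count and main risks

**Total steps:** 13. **Longest linear sequence:** 10 (steps 1–4, then 8–13).

**The three steps most likely to fail, each with a fallback**

1. **Step 12 (cascade with O-termination at a very hindered carbinol).**
   - Give up the oxa-bridge. First dehydrate 15 to the enone.
   - Run the diepoxide cascade with simple proton-loss termination, which gives a mixture of exo and endo C10 alkenes.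
   - Install C10–OH by Mukaiyama HAT hydration (Mn(dpm)3, PhSiH3, O2). Both alkene isomers converge on one tertiary radical, which is trapped anti to the axial C6 methyl.
2. **Step 11 (SN2 opening at C18, syn-axial to a C23 methyl, with base-induced epoxide isomerisation competing).**
   - Switch to a radical closure. Keep C18=C19 as the alkene by doing a Lemieux–Johnson cleavage of the isopropenyl group of 4 in place of steps 3–4.
   - After step 10, α-iodinate C17 and run a 6-exo α-keto-radical cyclisation (Et3B/O2).
   - Trap the tertiary C19 radical with O2 from the convex face.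
3. **Step 1 (ee and yield for an alkenyl Grignard on a γ,γ-disubstituted enone).**
   - Move the source of chirality. Make racemic 4 by a plain CuI-catalysed addition, triflation and methylation.
   - Obtain enantioenriched 5 by kinetic resolution in step 3, using a chiral-dioxirane (Shi) epoxidation of the racemic 1,3-disubstituted cyclohexene.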